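**Strategy.** The decalin is disconnected at the ring A bond C7–C8 and the ring-fusion bond C4–C9 (labels in remark 1). Both form in one flask: the γ-carbon (C8) of a tiglic aldehyde silyl dienol ether adds to C7 of an acyclic isopropenyl dienynyl ketone, and the (E)-2-methylenal thus unveiled is captured by the C24=C2–C3=C4 diene in an intramolecular Diels–Alder reaction under one chiral oxazaborolidinium catalyst. The step exploits the C5 oxygen of ring A as an enone carbonyl and C8–C11 with its methyl as tiglic aldehyde; it closes rings A and B and sets C4, C9, C10, C24. A diyne macrocyclisation and Z,Z-reduction finish the lactone.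

Key step: step 5

Remark 1 (labels): atoms are numbered along the target SMILES: C1 vinylic methyl, C2=C3 ring B alkene, C4 and C9 ring-fusion carbons, C5 ring A carbinol, C6 (methyl-bearing), C7 and C8 ring A methylenes, C10 quaternary carbon, C11 lactone carbonyl, C12 lactone carbinol, C13–C15, C16=C17 (C17 bears CO2H), C18 (OH), C19 (methyl), C20=C21–C22=C23, C24 ring B CH. Ring A = C4–C9; ring B = C2, C3, C4, C9, C10, C24.

Remark 2 (assumption): the enantiomers of the oxazaborolidinium catalyst (step 5) and of the Ipc2B reagent (step 12) are written according to the usual facial models; if the sense proves opposite, the antipode is used.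

**Route**

Step 1
Reactants: 1 3-(trimethylsilyl)prop-2-ynal; 2 2-(triphenylphosphoranylidene)propanal
Product: 3 (E)-2-methyl-5-(trimethylsilyl)pent-2-en-4-ynal
Conditions: CH2Cl2, 0 °C → rt
Reagents that add atoms: none
Why: Wittig olefination of the reactive ynal with a stabilised α-methyl ylide should give the (E)-trisubstituted enal, which is too hindered to react a second time.

Step 2
Reactants: 3 enynal; 4 diethyl {2-[methoxy(methyl)amino]-2-oxoethyl}phosphonate
Product: 5 (2E,4E)-N-methoxy-N,4-dimethyl-7-(trimethylsilyl)hepta-2,4-dien-6-ynamide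
Conditions: NaH, THF, 0 °C → rt
Reagents that add atoms: none
Why: Horner–Wadsworth–Emmons olefination with a stabilised phosphonate anion should give the (E)-alkene and leaves the alkynylsilane untouched.

Step 3
Reactants: 5 Weinreb dienamide; 6 isopropenylmagnesium bromide
Product: 7 (4E,6E)-2,6-dimethyl-9-(trimethylsilyl)nona-1,4,6-trien-8-yn-3-one
Conditions: THF, −78 → 0 °C; inverse quench into cold 1 M HCl
Reagents that add atoms: none
Why: Weinreb ketone synthesis, in which the chelated tetrahedral intermediate prevents over-addition and the acidic inverse quench keeps the released hydroxylamine from adding to the divinyl ketone.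

Step 4
Reactants: 8 (E)-2-methylbut-2-enal (tiglic aldehyde)
Product: 9 (E)-trimethyl[(2-methylbuta-1,3-dien-1-yl)oxy]silane
Conditions: TMSOTf, Et3N, Et2O, 0 °C → rt
Reagents that add atoms: trimethylsilyl trifluoromethanesulfonate, C[Si](C)(C)OS(=O)(=O)C(F)(F)F
Why: soft γ-enolisation of the enal (silyl dienol ether formation) gives the vinylogous nucleophile; its O-alkene geometry is lost later and is irrelevant.

Step 5
Reactants: 7 trienynone; 9 silyl dienol ether
Product: 12 trans-fused keto aldehyde (C5 ketone; C10 formyl; C24 silylethynyl), via open-chain Michael adduct 10 (not isolated), via bis-silyl cycloadduct 11 (not isolated)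
Conditions: N-protonated (R)-3,3-diphenyl-1-(o-tolyl)tetrahydropyrrolo[1,2-c][1,3,2]oxazaborole bis(trifluoromethanesulfonyl)imide salt (20 mol%), Ph3PO (20 mol%), CH2Cl2, −78 °C (slow addition of 9) → −20 °C; then aq. citric acid, THF, 0 °C
Reagents that add atoms: none
Why: Proposed new method: the Lewis acid activates the ketone of 7 in its s-trans form so that the terminal γ-carbon of 9 adds to C7 (vinylogous Mukaiyama–Michael addition; closest precedent: oxazaborolidinium-catalysed Mukaiyama–Michael additions to enones), Ph3PO shuttling the silyl group to O5 to leave the (E)-silyl enol ether and (E)-2-methylenal of 10. The same catalyst then binds the enal, and the C24=C2–C3=C4 diene adds to C9=C10 in a concerted suprafacial [4+2] step (closest precedent: oxazaborolidinium-catalysed intramolecular Diels–Alder reactions of 2-methyl trienals). Ring B closes as the cyclohexene of the cycloaddition and ring A as the six-membered tether ring through the C4–C9 bond. C9 and C10 follow from the (E)-dienophile and C24 and C4 from the (E,E)-diene; their mutual relation comes from the endo-formyl, exo-tether transition state reached from the s-trans C4–C5 rotamer, the absolute sense from the catalyst, and C6 from axial protonation of the enol ether on work-up (equatorial methyl). The step needs γ- over α-attack and conjugate addition over [4+2] addition of 9 across the isopropenyl ketone, secured by the α-methyl group of 9 and by the (E)-enal, which cannot close back onto C6. It also needs trans over cis ring fusion, secured by the endo preference of the Lewis-acid-bound formyl group.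

Step 6
Reactants: 12 keto aldehyde
Product: 13 keto acid (C11 carboxylic acid)
Conditions: NaClO2, NaH2PO4, 2-methyl-2-butene, t-BuOH/H2O, 0 °C
Reagents that add atoms: sodium chlorite, [Na+].[O-]Cl=O
Why: Pinnick oxidation converts the non-enolisable neopentyl aldehyde to the acid in a buffered medium that should not conjugate the β,γ-unsaturated ketone.

Step 7
Reactants: 13 keto acid
Product: 14 hydroxy acid (equatorial C5 alcohol)
Conditions: NaBH4, CeCl3·7H2O, MeOH, −78 °C
Reagents that add atoms: none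
Why: Luche reduction, in which the small hydride should attack the locked trans-decalone along the axial trajectory, between two equatorial α-substituents, to give the equatorial C5 alcohol.

Step 8
Reactants: 14 hydroxy acid
Product: 16 decalin acid (C5 OTBS; C24 ethynyl), via bis-TBS derivative 15 (not isolated)
Conditions: TBSOTf, 2,6-lutidine, CH2Cl2, −78 → 0 °C; then K2CO3, MeOH, rt
Reagents that add atoms: tert-butyldimethylsilyl trifluoromethanesulfonate, CC(C)(C)[Si](C)(C)OS(=O)(=O)C(F)(F)F
Why: silylation of the hindered alcohol, followed by mild methanolysis that cleaves only the silyl ester and the alkynyl C–Si bond.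

Step 9
Reactants: 17 (R)-2-methyloxirane; 18 (4-bromobut-1-yn-1-yl)trimethylsilane
Product: 20 (R)-7-(trimethylsilyl)hept-6-yn-2-ol, via Grignard reagent 19 (not isolated)
Conditions: Mg, THF; then CuI (10 mol%), 17, −30 → 0 °C
Reagents that add atoms: none
Why: copper-catalysed Grignard opening of the epoxide at its unsubstituted carbon leaves the chiral-pool stereocentre (C12, R) untouched.

Step 10
Reactants: 20 alcohol
Product: 21 (R)-triethyl{[7-(trimethylsilyl)hept-6-yn-2-yl]oxy}silane
Conditions: TESCl, imidazole, CH2Cl2, 0 °C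
Reagents that add atoms: chlorotriethylsilane, CC[Si](Cl)(CC)CC
Why: silyl ether formation gives a C12 protecting group that can later be removed in the presence of TBS ethers.

Step 11
Reactants: 21 TES ether
Product: 23 (R)-7-[(triethylsilyl)oxy]oct-2-ynal, via lithium acetylide 22 (not isolated)
Conditions: MeLi·LiBr, THF, 0 °C → rt; then DMF, −78 → 0 °C; aq. KH2PO4
Reagents that add atoms: N,N-dimethylformamide, CN(C)C=O
Why: MeLi·LiBr cleaves the alkynyl C–Si bond to the lithium acetylide, which is formylated by DMF.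

Step 12
Reactants: 23 ynal; 24 cis-but-2-ene
Product: 27 (3S,4R,10R)-3-methyl-10-[(triethylsilyl)oxy]undec-1-en-5-yn-4-ol, via (Z)-crotylpotassium 25 (not isolated), via (Z)-crotyldiisopinocampheylborane 26 (not isolated)
Conditions: 24, KOt-Bu, n-BuLi, THF, −78 → −45 °C; (+)-Ipc2BOMe, −78 °C; BF3·OEt2; 23, −78 °C; then NaOH, H2O2
Reagents that add atoms: none
Why: Brown crotylboration, in which the (Z)-crotyl unit reacts through a closed chair transition state to give the syn C18/C19 pair and the isopinocampheyl groups set the absolute sense (C18 R, C19 S).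

Step 13
Reactants: 27 propargylic alcohol
Product: 29 (R,E)-2-[(1R,2S)-1-hydroxy-2-methylbut-3-en-1-yl]-7-[(triethylsilyl)oxy]oct-2-enoic acid, via alkenylmagnesium chloride 28 (not isolated)
Conditions: i-BuMgCl (3.5 equiv), Cp2TiCl2 (10 mol%), Et2O, 0 °C → rt; then CO2, −40 → 0 °C; aq. NH4Cl
Reagents that add atoms: carbon dioxide, O=C=O
Why: Cp2TiCl2-catalysed, alkoxide-directed syn-hydromagnesiation places magnesium on the alkyne carbon next to the carbinol, and carboxylation with retention gives the alkene with C15 trans to CO2H and cis to C18.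

Step 14
Reactants: 29 hydroxy acid
Product: 31 C18 tert-butyldimethylsilyl ether of acid 29, via bis-TBS derivative 30 (not isolated)
Conditions: TBSOTf, 2,6-lutidine, CH2Cl2, −78 → 0 °C; then K2CO3, MeOH/THF/H2O, rt
Reagents that add atoms: tert-butyldimethylsilyl trifluoromethanesulfonate, CC(C)(C)[Si](C)(C)OS(=O)(=O)C(F)(F)F
Why: silylation of the allylic alcohol and selective cleavage of the labile silyl ester, which blocks the hydroxyl before the acid is activated and so avoids β-lactone formation.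

Step 15
Reactants: 31 acid
Product: 32 2-(trimethylsilyl)ethyl ester of 31
Conditions: 2-(trimethylsilyl)ethanol, EDC·HCl, DMAP, CH2Cl2, rt
Reagents that add atoms: 2-(trimethylsilyl)ethanol, C[Si](C)(C)CCO
Why: Steglich-type carbodiimide esterification installs a fluoride-labile ester that can be removed together with the silyl ethers at the end.

Step 16
Reactants: 32 ester
Product: 33 2-(trimethylsilyl)ethyl (R,E)-2-[(1R,2R)-1-(tert-butyldimethylsilyloxy)-2-methyl-3-oxopropyl]-7-[(triethylsilyl)oxy]oct-2-enoate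
Conditions: OsO4 (2 mol%), NaIO4, 2,6-lutidine, dioxane/H2O, rt
Reagents that add atoms: osmium tetroxide, O=[Os](=O)(=O)=O; sodium periodate, [Na+].[O-]I(=O)(=O)=O
Why: Lemieux–Johnson cleavage, in which OsO4 should select the monosubstituted vinyl group over the hindered, electron-poor trisubstituted enoate.

Step 17
Reactants: 33 aldehyde
Product: 34 2-(trimethylsilyl)ethyl (R,E)-2-[(1R,2S)-1-(tert-butyldimethylsilyloxy)-2-methylbut-3-yn-1-yl]-7-[(triethylsilyl)oxy]oct-2-enoate
Conditions: dimethyl (1-diazo-2-oxopropyl)phosphonate, K2CO3, MeOH, 0 °C → rt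
Reagents that add atoms: dimethyl (1-diazo-2-oxopropyl)phosphonate, COP(=O)(OC)C(=[N+]=[N-])C(C)=O
Why: Ohira–Bestmann (Seyferth–Gilbert) homologation converts the aldehyde into the terminal alkyne under conditions mild enough to keep the α-stereocentre C19.

Step 18
Reactants: 34 alkyne
Product: 35 C12 alcohol (TES ether of 34 removed)
Conditions: PPTS (cat.), MeOH/CH2Cl2, 0 °C
Reagents that add atoms: none
Why: acid-catalysed methanolysis cleaves the triethylsilyl ether much faster than the hindered secondary TBS ether.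

Step 19
Reactants: 16 decalin acid; 35 alcohol
Product: 37 seco ester (C11–O–C12 ester carrying two terminal alkynes), via acid chloride 36 (not isolated)
Conditions: 16, 1-chloro-N,N,2-trimethylprop-1-en-1-amine, CH2Cl2, 0 °C → rt; then 35, DMAP, Et3N, CH2Cl2, 40 °C
Reagents that add atoms: none
Why: the neopentyl acid is activated as its acid chloride under neutral conditions and transferred by DMAP catalysis to the unhindered C12 hydroxyl with retention at C12.

Step 20
Reactants: 37 seco ester
Product: 38 macrocyclic 1,3-diyne (sixteen-membered lactone, C20≡C21–C22≡C23)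
Conditions: Cu(OAc)2 (10 equiv), pyridine/MeCN, 60 °C, slow addition, final concentration 1 mM
Reagents that add atoms: none
Why: Glaser–Eglinton oxidative coupling of the two terminal alkynes under high dilution closes the ring through an sp–sp bond, since the cis C10/C24 substituents hold both chains on the same face of ring B.

Step 21
Reactants: 38 macrocyclic diyne
Product: 39 protected (20Z,22Z)-diene macrolide
Conditions: Zn dust activated with Cu(OAc)2 and AgNO3, MeOH/H2O, 40 °C
Reagents that add atoms: none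
Why: Boland reduction, in which activated zinc reduces the conjugated diyne by cis addition to the (Z,Z)-diene and leaves the enoate and the ring B alkene alone.

Step 22
Reactants: 39 protected macrolide
Product: 40 target CNP0284457.3
Conditions: TBAF, THF, 0 → 40 °C; then aq. NH4Cl
Reagents that add atoms: none
Why: fluoride cleaves both TBS ethers and fragments the 2-(trimethylsilyl)ethyl ester to the free acid, while the hindered lactone should survive.

**Compound list**

1 | 3-(trimethylsilyl)prop-2-ynal | C[Si](C)(C)C#CC=O | starting material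
2 | 2-(triphenylphosphoranylidene)propanal | CC(C=O)=P(c1ccccc1)(c1ccccc1)c1ccccc1 | starting material
3 | (E)-2-methyl-5-(trimethylsilyl)pent-2-en-4-ynal | O=C/C(C)=C/C#C[Si](C)(C)C | intermediate
4 | diethyl {2-[methoxy(methyl)amino]-2-oxoethyl}phosphonate | CCOP(=O)(CC(=O)N(C)OC)OCC | starting material
5 | (2E,4E)-N-methoxy-N,4-dimethyl-7-(trimethylsilyl)hepta-2,4-dien-6-ynamide | CON(C)C(=O)/C=C/C(C)=C/C#C[Si](C)(C)C | intermediate
6 | isopropenylmagnesium bromide | C=C(C)[Mg]Br | starting material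
7 | (4E,6E)-2,6-dimethyl-9-(trimethylsilyl)nona-1,4,6-trien-8-yn-3-one | C=C(C)C(=O)/C=C/C(C)=C/C#C[Si](C)(C)C | intermediate
8 | (E)-2-methylbut-2-enal | C/C=C(\C)C=O | starting material
9 | (E)-trimethyl[(2-methylbuta-1,3-dien-1-yl)oxy]silane | C=C/C(C)=C/O[Si](C)(C)C | intermediate
10 | (2E,6E,8E,10E)-2,6,10-trimethyl-7-[(trimethylsilyl)oxy]-13-(trimethylsilyl)trideca-2,6,8,10-tetraen-12-ynal | C[Si](C)(C)O/C(=C(\C)CC/C=C(\C)C=O)/C=C/C(C)=C/C#C[Si](C)(C)C | intermediate
11 | trans-fused cycloadduct: C5 trimethylsilyl enol ether (C5=C6), C10 methyl and formyl (formyl cis to H9 and to the C24 substituent), C24 (trimethylsilyl)ethynyl | CC1=C[C@H]2C(O[Si](C)(C)C)=C(C)CC[C@@H]2[C@@](C)(C=O)[C@H]1C#C[Si](C)(C)C | intermediate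
12 | trans-decalin keto aldehyde: C5 ketone, equatorial C6 methyl, otherwise as 11 | CC1=C[C@H]2C(=O)[C@@H](C)CC[C@@H]2[C@@](C)(C=O)[C@H]1C#C[Si](C)(C)C | intermediate
13 | keto acid: as 12 with C11 carboxylic acid | CC1=C[C@H]2C(=O)[C@@H](C)CC[C@@H]2[C@@](C)(C(=O)O)[C@H]1C#C[Si](C)(C)C | intermediate
14 | hydroxy acid: as 13 with equatorial C5 hydroxyl (trans to the C6 methyl) | CC1=C[C@H]2[C@H](O)[C@@H](C)CC[C@@H]2[C@@](C)(C(=O)O)[C@H]1C#C[Si](C)(C)C | intermediate
15 | bis-TBS derivative of 14 (C5 silyl ether, C11 silyl ester) | CC1=C[C@H]2[C@H](O[Si](C)(C)C(C)(C)C)[C@@H](C)CC[C@@H]2[C@@](C)(C(=O)O[Si](C)(C)C(C)(C)C)[C@H]1C#C[Si](C)(C)C | intermediate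
16 | decalin acid: C5 OTBS, C11 acid, C24 ethynyl | CC1=C[C@H]2[C@H](O[Si](C)(C)C(C)(C)C)[C@@H](C)CC[C@@H]2[C@@](C)(C(=O)O)[C@H]1C#C | intermediate
17 | (R)-2-methyloxirane | C[C@@H]1CO1 | starting material
18 | (4-bromobut-1-yn-1-yl)trimethylsilane | C[Si](C)(C)C#CCCBr | starting material
19 | [4-(trimethylsilyl)but-3-yn-1-yl]magnesium bromide | C[Si](C)(C)C#CCC[Mg]Br | intermediate
20 | (R)-7-(trimethylsilyl)hept-6-yn-2-ol | C[C@@H](O)CCCC#C[Si](C)(C)C | intermediate
21 | (R)-triethyl{[7-(trimethylsilyl)hept-6-yn-2-yl]oxy}silane | C[C@@H](O[Si](CC)(CC)CC)CCCC#C[Si](C)(C)C | intermediate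
22 | lithium acetylide of (R)-triethyl(hept-6-yn-2-yloxy)silane | C[C@@H](O[Si](CC)(CC)CC)CCCC#C[Li] | intermediate
23 | (R)-7-[(triethylsilyl)oxy]oct-2-ynal | C[C@@H](O[Si](CC)(CC)CC)CCCC#CC=O | intermediate
24 | cis-but-2-ene | C/C=C\C | starting material
25 | (Z)-but-2-en-1-ylpotassium | [K+].[CH2-]/C=C\C | intermediate
26 | (Z)-but-2-en-1-yl-bis[(+)-isopinocampheyl]borane | C/C=C\CB([C@H]1C[C@H]2C[C@@H]([C@@H]1C)C2(C)C)[C@H]1C[C@H]2C[C@@H]([C@@H]1C)C2(C)C | intermediate
27 | (3S,4R,10R)-3-methyl-10-[(triethylsilyl)oxy]undec-1-en-5-yn-4-ol | C[C@@H](O[Si](CC)(CC)CC)CCCC#C[C@H](O)[C@@H](C)C=C | intermediate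
28 | alkenylmagnesium chloride alkoxide (Mg on C17, cis to H16) | C[C@@H](O[Si](CC)(CC)CC)CCC/C=C(/[Mg]Cl)[C@H](O[Mg]Cl)[C@@H](C)C=C | intermediate
29 | (R,E)-2-[(1R,2S)-1-hydroxy-2-methylbut-3-en-1-yl]-7-[(triethylsilyl)oxy]oct-2-enoic acid | C[C@@H](O[Si](CC)(CC)CC)CCC/C=C(/C(=O)O)[C@H](O)[C@@H](C)C=C | intermediate
30 | bis-TBS derivative of 29 (C18 silyl ether, silyl ester) | C[C@@H](O[Si](CC)(CC)CC)CCC/C=C(/C(=O)O[Si](C)(C)C(C)(C)C)[C@H](O[Si](C)(C)C(C)(C)C)[C@@H](C)C=C | intermediate
31 | (R,E)-2-[(1R,2S)-1-(tert-butyldimethylsilyloxy)-2-methylbut-3-en-1-yl]-7-[(triethylsilyl)oxy]oct-2-enoic acid | C[C@@H](O[Si](CC)(CC)CC)CCC/C=C(/C(=O)O)[C@H](O[Si](C)(C)C(C)(C)C)[C@@H](C)C=C | intermediate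
32 | 2-(trimethylsilyl)ethyl ester of 31 | C[C@@H](O[Si](CC)(CC)CC)CCC/C=C(/C(=O)OCC[Si](C)(C)C)[C@H](O[Si](C)(C)C(C)(C)C)[C@@H](C)C=C | intermediate
33 | 2-(trimethylsilyl)ethyl (R,E)-2-[(1R,2R)-1-(tert-butyldimethylsilyloxy)-2-methyl-3-oxopropyl]-7-[(triethylsilyl)oxy]oct-2-enoate | C[C@@H](O[Si](CC)(CC)CC)CCC/C=C(/C(=O)OCC[Si](C)(C)C)[C@H](O[Si](C)(C)C(C)(C)C)[C@@H](C)C=O | intermediate
34 | 2-(trimethylsilyl)ethyl (R,E)-2-[(1R,2S)-1-(tert-butyldimethylsilyloxy)-2-methylbut-3-yn-1-yl]-7-[(triethylsilyl)oxy]oct-2-enoate | C[C@@H](O[Si](CC)(CC)CC)CCC/C=C(/C(=O)OCC[Si](C)(C)C)[C@H](O[Si](C)(C)C(C)(C)C)[C@@H](C)C#C | intermediate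
35 | 2-(trimethylsilyl)ethyl (R,E)-2-[(1R,2S)-1-(tert-butyldimethylsilyloxy)-2-methylbut-3-yn-1-yl]-7-hydroxyoct-2-enoate | C[C@@H](O)CCC/C=C(/C(=O)OCC[Si](C)(C)C)[C@H](O[Si](C)(C)C(C)(C)C)[C@@H](C)C#C | intermediate
36 | acid chloride of 16 | CC1=C[C@H]2[C@H](O[Si](C)(C)C(C)(C)C)[C@@H](C)CC[C@@H]2[C@@](C)(C(=O)Cl)[C@H]1C#C | intermediate
37 | seco ester: C11 acyl of 16 on the C12 oxygen of 35, two terminal alkynes | CC1=C[C@H]2[C@H](O[Si](C)(C)C(C)(C)C)[C@@H](C)CC[C@@H]2[C@@](C)(C(=O)O[C@H](C)CCC/C=C(/C(=O)OCC[Si](C)(C)C)[C@H](O[Si](C)(C)C(C)(C)C)[C@@H](C)C#C)[C@H]1C#C | intermediate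
38 | macrocyclic 1,3-diyne (C20≡C21–C22≡C23), C5 and C18 OTBS, TMSE ester | CC1=C[C@H]2[C@H](O[Si](C)(C)C(C)(C)C)[C@@H](C)CC[C@@H]2[C@@]2(C)C(=O)O[C@H](C)CCC/C=C(/C(=O)OCC[Si](C)(C)C)[C@H](O[Si](C)(C)C(C)(C)C)[C@@H](C)C#CC#C[C@@H]12 | intermediate
39 | protected (20Z,22Z)-diene macrolide | CC1=C[C@H]2[C@H](O[Si](C)(C)C(C)(C)C)[C@@H](C)CC[C@@H]2[C@@]2(C)C(=O)O[C@H](C)CCC/C=C(/C(=O)OCC[Si](C)(C)C)[C@H](O[Si](C)(C)C(C)(C)C)[C@@H](C)/C=C\C=C/[C@@H]12 | intermediate
40 | CNP0284457.3 | CC1=C[C@H]2[C@H](O)[C@@H](C)CC[C@@H]2[C@@]2(C)C(=O)O[C@H](C)CCC/C=C(/C(=O)O)[C@H](O)[C@@H](C)/C=C\C=C/[C@@H]12 | target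

**Step count.** Total: 22 steps. Longest linear sequence: 14 steps (steps 9–18, then 19–22).

**Steps most likely to fail**

1. Step 5 (proposed new method). The dienol ether may add across the isopropenyl ketone in a stepwise [4+2] sense, or the activated divinyl ketone may undergo Nazarov-type electrocyclisation, instead of conjugate addition. The cycloaddition may also show exo orientation or poor facial selection, and the ring B alkene may migrate into conjugation with the C5 ketone on work-up. The fallback uses known chemistry, sets out from compound 3 and returns at compound 16. Wittig reaction of 3 with (triphenylphosphoranylidene)acetaldehyde gives (2E,4E)-4-methyl-7-(trimethylsilyl)hepta-2,4-dien-6-ynal F1. A boron-mediated Evans syn-aldol reaction with (R)-4-benzyl-3-propionyloxazolidin-2-one (Bu2BOTf, i-Pr2NEt) gives the aldol imide F2, which sets C5 and C6. TBSOTf gives the silyl ether F3, LiBH4 the primary alcohol F4, and I2/PPh3/imidazole the iodide F5. Nickel-catalysed reductive allylation of F5 with methyl (E)-4-acetoxy-2-methylbut-2-enoate (NiCl2(dme), 4,4′-di-tert-butyl-2,2′-bipyridine, Zn, MgCl2, pyridine, DMA) forms C7–C8 and gives the trienoate F6. Heating F6 in toluene in the same flask gives the intramolecular Diels–Alder adduct F7 through the chair-like, all-equatorial tether, so the two bonds still form in one operation. K2CO3/MeOH gives the terminal alkyne F8, and LiI in refluxing pyridine demethylates the ester to 16.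

2. Step 20. Intermolecular coupling may lead to oligomers, or closure to the rod-containing sixteen-membered ring may fail. The fallback closes the ring at the ester instead; it sets out from compounds 34 and 16 and returns at compound 38. NBS/AgNO3 converts 34 into the bromoalkyne F12. Cadiot–Chodkiewicz coupling with 16 (CuCl, NH2OH·HCl, n-BuNH2) gives the open-chain diyne acid F13. PPTS/MeOH frees the C12 hydroxyl to give the seco acid F14. Yamaguchi macrolactonisation (2,4,6-trichlorobenzoyl chloride, Et3N, then DMAP, toluene, high dilution) gives 38.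

3. Step 13. The terminal vinyl group may be hydrometallated in competition, or the regiochemistry of magnesium delivery may erode. The fallback sets out from compound 27 and returns at compound 32. Syn-hydrostannation (Bu3SnH, PdCl2(PPh3)2, THF) gives the carbinol-proximal alkenylstannane F9. Iodine gives the alkenyl iodide F10 with retention. Carbonylation (Pd(OAc)2, PPh3, CO, 2-(trimethylsilyl)ethanol, Et3N) gives the hydroxy ester F11, and TBSOTf/2,6-lutidine gives 32.

**Further compounds**

F1 | step 5 | (2E,4E)-4-methyl-7-(trimethylsilyl)hepta-2,4-dien-6-ynal | O=C/C=C/C(C)=C/C#C[Si](C)(C)C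
F2 | step 5 | (R)-4-benzyl-3-[(2R,3S,4E,6E)-3-hydroxy-2,6-dimethyl-9-(trimethylsilyl)nona-4,6-dien-8-ynoyl]oxazolidin-2-one | C[Si](C)(C)C#C/C=C(C)/C=C/[C@H](O)[C@@H](C)C(=O)N1C(=O)OC[C@H]1Cc1ccccc1
F3 | step 5 | tert-butyldimethylsilyl ether of F2 | C[Si](C)(C)C#C/C=C(C)/C=C/[C@H](O[Si](C)(C)C(C)(C)C)[C@@H](C)C(=O)N1C(=O)OC[C@H]1Cc1ccccc1
F4 | step 5 | primary alcohol from reductive removal of the auxiliary | C[Si](C)(C)C#C/C=C(C)/C=C/[C@H](O[Si](C)(C)C(C)(C)C)[C@@H](C)CO
F5 | step 5 | primary iodide from F4 | C[Si](C)(C)C#C/C=C(C)/C=C/[C@H](O[Si](C)(C)C(C)(C)C)[C@@H](C)CI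
F6 | step 5 | methyl (E,E,E)-trienynoate (not isolated) | C[Si](C)(C)C#C/C=C(C)/C=C/[C@H](O[Si](C)(C)C(C)(C)C)[C@@H](C)CC/C=C(\C)C(=O)OC
F7 | step 5 | trans-decalin methyl ester with C5 OTBS and C24 (trimethylsilyl)ethynyl | CC1=C[C@H]2[C@H](O[Si](C)(C)C(C)(C)C)[C@@H](C)CC[C@@H]2[C@@](C)(C(=O)OC)[C@H]1C#C[Si](C)(C)C
F8 | step 5 | methyl ester of 16 | CC1=C[C@H]2[C@H](O[Si](C)(C)C(C)(C)C)[C@@H](C)CC[C@@H]2[C@@](C)(C(=O)OC)[C@H]1C#C
F9 | step 13 | C17 tributylstannyl alkene from 27 | C[C@@H](O[Si](CC)(CC)CC)CCC/C=C(/[Sn](CCCC)(CCCC)CCCC)[C@H](O)[C@@H](C)C=C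
F10 | step 13 | C17 iodoalkene | C[C@@H](O[Si](CC)(CC)CC)CCC/C=C(/I)[C@H](O)[C@@H](C)C=C
F11 | step 13 | 2-(trimethylsilyl)ethyl ester with free C18 hydroxyl | C[C@@H](O[Si](CC)(CC)CC)CCC/C=C(/C(=O)OCC[Si](C)(C)C)[C@H](O)[C@@H](C)C=C
F12 | step 20 | 1-bromoalkyne from 34 | C[C@@H](O[Si](CC)(CC)CC)CCC/C=C(/C(=O)OCC[Si](C)(C)C)[C@H](O[Si](C)(C)C(C)(C)C)[C@@H](C)C#CBr
F13 | step 20 | open-chain diyne acid with C12 OTES | CC1=C[C@H]2[C@H](O[Si](C)(C)C(C)(C)C)[C@@H](C)CC[C@@H]2[C@@](C)(C(=O)O)[C@H]1C#CC#C[C@H](C)[C@@H](O[Si](C)(C)C(C)(C)C)/C(=C\CCC[C@@H](C)O[Si](CC)(CC)CC)C(=O)OCC[Si](C)(C)C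
F14 | step 20 | seco hydroxy acid | CC1=C[C@H]2[C@H](O[Si](C)(C)C(C)(C)C)[C@@H](C)CC[C@@H]2[C@@](C)(C(=O)O)[C@H]1C#CC#C[C@H](C)[C@@H](O[Si](C)(C)C(C)(C)C)/C(=C\CCC[C@@H](C)O)C(=O)OCC[Si](C)(C)C
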